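Readings and results were generated by integration from invented constants.

Reciprocal molarity is the unit of what a charge of catalyst has achieved by a given time. The alpha run stands at 0.986 M⁻¹ at 41 h. Call this its reach: the natural logarithm of [reagent]/[starting material] at that time, over the same ratio at the start, divided by the excess of reagent charged. For a rate first order in each of the two, the reach is the rate constant times the working catalyst, summed over time, so the amounts of substrate drop out of it.

| setting | alpha | theta | eta | zeta | epsilon |
|---|---|---|---|---|---|
| starting material | 0.800 M | 0.480 M | 0.800 M | 0.800 M | 0.260 M |
| reagent | 0.960 M | 0.640 M | 0.960 M | 0.960 M | 0.960 M |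
| free catalyst | 0.0800 M | 0.0800 M | 0.0400 M | 0.0800 M | 0.240 M |
| product |  |  |  | 0.240 M |  |
| time |  |  |  |  | 41 h |

- alpha run (time / h: [product] / M): 2.3: 0.058; 7.1: 0.167; 14: 0.278; 21: 0.316; 31: 0.384; 41: 0.405
- theta run (time / h: [product] / M): 2.3: 0.031; 7.1: 0.077; 14: 0.117; 21: 0.142; 31: 0.195; 41: 0.197
- eta run (time / h: [product] / M): 2.3: 0.056; 7.1: 0.117; 14: 0.191; 21: 0.226; 31: 0.270; 41: 0.267
- zeta run (time / h: [product] / M): 2.3: 0.303; 7.1: 0.412; 14: 0.507; 21: 0.573; 31: 0.616; 41: 0.632

(readings scatter by 0.008 M)

1. apparent order in [free catalyst] of the starting rate, round the charge of the alpha run (the rate where two percent of its starting material have turned into product)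
2. the theta run starts with 0.320 M less of starting material and of reagent than the alpha run, and with no product. Compared where both hold the same amount of starting material, once fifteen percent of what the theta run was charged with has turned into product, is the theta run faster, slower or alike (within a tenth)?
3. product in the epsilon run at 41 h, as a share of the starting material charged

- Overall: starting material + reagent -> product, with free catalyst as catalyst.
- Constant volume, constant temperature.
- An order is taken over about fifteen percent of the charge, up and down.

The readings support that order. The theta run, with another charge of starting material and reagent but the same free catalyst, has a reach of 1.00 M⁻¹ at 41 h. The zeta run, counted by the product made above its charge, has 0.928 M⁻¹. So the stall in these runs follows the catalyst and its age, and the end of a run is the point where its reach stops growing.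

Two views part over the epsilon run, whose free catalyst is 3.00 times the alpha charge. The first view is my own reckoning. It treats the catalyst as a fixed budget, so the reach at 41 h scales with the charge, and the eta run seems to agree: its reach of 0.501 M⁻¹ is 0.508 of the alpha value. Scaling the alpha reach by that factor turns 0.260 M of starting material, the limiting reagent, into a product share of 90.5 %.

The second view is the forecast's. It reads the eta curve as about 0.63 of the alpha curve early and about 0.52 late, and takes from the early figure an order in catalyst of about 0.65. It holds that “The stall is therefore time-driven catalyst death.” It puts the epsilon reach near 2.3 and gives 85 %, with 0.63 for the order and faster for the theta comparison.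

The flask gives 84.0 % for the epsilon run, nearer the forecast than my reckoning, with faster for the theta comparison and an order of 0.54.

    2 free catalyst ⇌ catalyst dimer, settled at all times (372.0 M⁻¹)
    free catalyst + starting material + reagent → product + free catalyst (4.320 M⁻² h⁻¹)
    free catalyst → spent catalyst (0.3485 h⁻¹)

That order goes with the early rate of the eta run, 0.021 M h⁻¹, which is 0.68 of the alpha rate at the same amount of product, on catalyst charges differing by a factor of 2.00. Read back, the epsilon result is a reach of 2.25 M⁻¹, which is 2.28 times the alpha reach. Proportion keeps the span from the eta charge to the alpha charge, where the reach at 41 h goes from 0.501 M⁻¹ to 0.986 M⁻¹.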